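**Plan**

- Retrosynthesis first removes the ring B benzyl ester, then cuts the ring A C3–CO2H carbon (back through C3–CHO to C3–H) and the 4-O–CH3 bond, leaving an orsellinate depside.
- Ring A is then opened at C1–C6: its C1–C6 are chain carbons C2–C7 of a 3,5,7-trioxooctanoyl unit. Chain C1 is the depside carbonyl, the 2- and 4-oxygens are the C3 and C5 ketone oxygens, and the 6-methyl is C8, so the hindered aryl ester can exist before ring A does.
- The open chain is cut at the acyl–O bond to ring B (acylketene plus the 4-OH of a β-orcinolcarboxylate) and at chain C4–C5 and C6–C7 (two acetylations of 2,2,6-trimethyl-1,3-dioxin-4-one).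
- Forward: ring B is bought as the arene and only re-esterified. The chain is grown on the dioxinone and joined to ring B by ketene capture, ring A (the only ring made) closes by aldol addition and dehydration, and O-methylation, C3 formylation, oxidation and hydrogenolysis follow.
- Stereochemistry: the target has no stereocentre; the two transient ones of the aldol intermediate vanish on aromatisation.

Key step: step 6

Assumption: 10 is drawn as its all-keto tautomer although enol forms should dominate, and metal enolates, phenoxides and carboxylates generated by the bases are treated as ionised forms of the numbered compounds.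

**Route**

Step 1
Reactants: 1 2,2,6-trimethyl-4H-1,3-dioxin-4-one; 2 acetyl chloride
Product: 3 2,2-dimethyl-6-(2-oxopropyl)-4H-1,3-dioxin-4-one
Conditions: 1 (2 equiv), LiN(SiMe3)2 (2 equiv), THF, −78 °C; then 2 (1 equiv), −78 °C; 1 M HCl
Reagents that add atoms: none
Why: Deprotonation of the 6-methyl group gives the lithium dienolate, which is C-acylated at that carbon (vinylogous Claisen condensation), the second equivalent of enolate taking up the proton of the more acidic product.

Step 2
Reactants: 3 2,2-dimethyl-6-(2-oxopropyl)-4H-1,3-dioxin-4-one; 4 N-methoxy-N-methylacetamide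
Product: 5 6-(2,4-dioxopentyl)-2,2-dimethyl-4H-1,3-dioxin-4-one
Conditions: LiN(iPr)2 (2.2 equiv), THF, −78 °C; then 4, −78 to 0 °C; 1 M HCl
Reagents that add atoms: none
Why: Double deprotonation (doubly activated CH2 first, terminal methyl second) gives a dianion that undergoes Claisen-type acylation at the more reactive terminal carbon, and the chelated tetrahedral adduct of the Weinreb amide prevents over-addition.

Step 3
Reactants: 6 methyl 2,4-dihydroxy-3,6-dimethylbenzoate
Product: 7 2,4-dihydroxy-3,6-dimethylbenzoic acid
Conditions: conc. H2SO4, 0 °C to rt, short contact; poured onto ice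
Reagents that add atoms: water, O
Why: Acid hydrolysis by the acylium-ion pathway suits this di-ortho-substituted benzoate, because the aroyl cation is stabilised by the ortho and para hydroxyls; keeping the mixture cold should suppress sulfonation and decarboxylation.

Step 4
Reactants: 7 2,4-dihydroxy-3,6-dimethylbenzoic acid
Product: 8 benzyl 2,4-dihydroxy-3,6-dimethylbenzoate
Conditions: BnBr (1.05 equiv), KHCO3 (1.1 equiv), DMF, rt
Reagents that add atoms: benzyl bromide, BrCc1ccccc1
Why: SN2 alkylation of the carboxylate; hydrogen carbonate ionises only the carboxylic acid, so the phenols are not benzylated.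

Step 5
Reactants: 5 6-(2,4-dioxopentyl)-2,2-dimethyl-4H-1,3-dioxin-4-one; 8 benzyl 2,4-dihydroxy-3,6-dimethylbenzoate
Product: 10 benzyl 2-hydroxy-3,6-dimethyl-4-(3,5,7-trioxooctanoyloxy)benzoate, via acylketene oct-1-ene-1,3,5,7-tetrone 9 (not isolated)
Conditions: 5 (1.1 equiv), 8 (1.0 equiv), toluene (0.2 M), 110 °C, N2 stream, about 45 min; concentrated and used crude
Reagents that add atoms: none
Why: Thermal cycloreversion of the dioxinone releases acetone and acylketene 9, which should be captured by the free, unhindered 4-hydroxyl of 8; the 2-hydroxyl is hydrogen bonded to the benzyl ester and flanked by two ortho substituents, and the moderate concentration favours capture over self-lactonisation.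

Step 6
Reactants: 10 benzyl 2-hydroxy-3,6-dimethyl-4-(3,5,7-trioxooctanoyloxy)benzoate
Product: 12 benzyl 4-(2,4-dihydroxy-6-methylbenzoyloxy)-2-hydroxy-3,6-dimethylbenzoate, via cyclic aldol adduct 11 (not isolated)
Conditions: Et3N (0.5 equiv), CH2Cl2, 0 °C to rt; then CF3CO2H (5 equiv), rt
Reagents that add atoms: none
Why: Et3N reversibly ionises the enolised polycarbonyl chain, and the enolate carbon C2 (between the aryl ester carbonyl and the C3 ketone) adds to the C7 methyl ketone to form the ring A C1–C6 bond in aldol 11; acid then drives loss of water and tautomerisation of the C3 and C5 ketones to the 2- and 4-hydroxyls. The closest known reaction type is the base-then-acid aldol aromatisation of 3,5,7-triketo esters derived from diketo-dioxinones to resorcylates. Ring A closes in a 6-(enolexo)-exo-trig mode. No stereocentre survives, since the two created in 11 are erased on aromatisation. The step needs the C2-to-C7 aldol to outrun C6-to-C1 Claisen closure, lactonisation of the C5 enol oxygen onto C1 and C8-to-C3 aldol; C2 is doubly activated whereas C8 is an unactivated methyl ketone position, a weak amine in a non-polar, non-nucleophilic solvent keeps the enolate ion-paired so that ring B phenoxide is a poor leaving group, and dehydration on acidification makes the aldol irreversible.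

Step 7
Reactants: 12 benzyl 4-(2,4-dihydroxy-6-methylbenzoyloxy)-2-hydroxy-3,6-dimethylbenzoate
Product: 13 benzyl 2-hydroxy-4-(2-hydroxy-4-methoxy-6-methylbenzoyloxy)-3,6-dimethylbenzoate
Conditions: MeI (1.1 equiv), K2CO3 (1.1 equiv), acetone, rt
Reagents that add atoms: iodomethane, CI
Why: Williamson etherification; the ring A 4-hydroxyl is the only phenol without an intramolecular hydrogen bond and the most acidic (para to the ester carbonyl), whereas both ortho hydroxyls are chelated to ester carbonyls.

Step 8
Reactants: 13 benzyl 2-hydroxy-4-(2-hydroxy-4-methoxy-6-methylbenzoyloxy)-3,6-dimethylbenzoate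
Product: 14 benzyl 4-(3-formyl-2-hydroxy-4-methoxy-6-methylbenzoyloxy)-2-hydroxy-3,6-dimethylbenzoate
Conditions: MgCl2 (4 equiv), Et3N (8 equiv), paraformaldehyde (10 equiv), MeCN, 80 °C; then 1 M HCl
Reagents that add atoms: paraformaldehyde (formaldehyde units), C=O
Why: Casnati–Skattebøl ortho-formylation: the chloromagnesium phenoxide of the ring A 2-hydroxyl delivers formaldehyde to the adjacent carbon and a second formaldehyde accepts hydride from the benzylic alkoxide; ring A C3 is the only unsubstituted carbon ortho to a phenol in 13, because the ring B hydroxyl lies between the ester carbon and a methyl.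

Step 9
Reactants: 14 benzyl 4-(3-formyl-2-hydroxy-4-methoxy-6-methylbenzoyloxy)-2-hydroxy-3,6-dimethylbenzoate
Product: 15 3-{[4-(benzyloxycarbonyl)-3-hydroxy-2,5-dimethylphenoxy]carbonyl}-2-hydroxy-6-methoxy-4-methylbenzoic acid
Conditions: NaClO2, NaH2PO4, 2-methyl-2-butene (excess), t-BuOH/THF/H2O, 0 °C to rt
Reagents that add atoms: sodium chlorite, [Na+].[O-]Cl=O
Why: Pinnick oxidation; chlorous acid adds to the aldehyde and fragments to the acid, and the alkene traps the hypochlorous acid so that the electron-rich rings should not be chlorinated while both esters stay intact.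

Step 10
Reactants: 15 3-{[4-(benzyloxycarbonyl)-3-hydroxy-2,5-dimethylphenoxy]carbonyl}-2-hydroxy-6-methoxy-4-methylbenzoic acid
Product: 16 squamatic acid, 3-[(4-carboxy-3-hydroxy-2,5-dimethylphenoxy)carbonyl]-2-hydroxy-6-methoxy-4-methylbenzoic acid
Conditions: H2 (1 atm), 10% Pd/C, EtOAc, rt
Reagents that add atoms: none
Why: Catalytic hydrogenolysis cleaves only the benzylic C–O bond of the benzyl ester; the aryl ester, the methyl ether and the free acids are inert at room temperature.

**Compound list**

1 | 2,2,6-trimethyl-4H-1,3-dioxin-4-one | CC1=CC(=O)OC(C)(C)O1 | starting material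
2 | acetyl chloride | CC(=O)Cl | starting material
3 | 2,2-dimethyl-6-(2-oxopropyl)-4H-1,3-dioxin-4-one | CC(=O)CC1=CC(=O)OC(C)(C)O1 | intermediate
4 | N-methoxy-N-methylacetamide | CC(=O)N(C)OC | starting material
5 | 6-(2,4-dioxopentyl)-2,2-dimethyl-4H-1,3-dioxin-4-one | CC(=O)CC(=O)CC1=CC(=O)OC(C)(C)O1 | intermediate
6 | methyl 2,4-dihydroxy-3,6-dimethylbenzoate | COC(=O)c1c(C)cc(O)c(C)c1O | starting material
7 | 2,4-dihydroxy-3,6-dimethylbenzoic acid | Cc1cc(O)c(C)c(O)c1C(=O)O | intermediate
8 | benzyl 2,4-dihydroxy-3,6-dimethylbenzoate | Cc1cc(O)c(C)c(O)c1C(=O)OCc1ccccc1 | intermediate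
9 | oct-1-ene-1,3,5,7-tetrone (diketo-acylketene, not isolated) | CC(=O)CC(=O)CC(=O)C=C=O | intermediate
10 | benzyl 2-hydroxy-3,6-dimethyl-4-(3,5,7-trioxooctanoyloxy)benzoate | CC(=O)CC(=O)CC(=O)CC(=O)Oc1cc(C)c(C(=O)OCc2ccccc2)c(O)c1C | intermediate
11 | benzyl 2-hydroxy-4-[(2-hydroxy-2-methyl-4,6-dioxocyclohexane-1-carbonyl)oxy]-3,6-dimethylbenzoate (cyclic aldol adduct, mixture of diastereomers and enol tautomers, not isolated) | CC1(O)CC(=O)CC(=O)C1C(=O)Oc1cc(C)c(C(=O)OCc2ccccc2)c(O)c1C | intermediate
12 | benzyl 4-(2,4-dihydroxy-6-methylbenzoyloxy)-2-hydroxy-3,6-dimethylbenzoate | Cc1cc(O)cc(O)c1C(=O)Oc1cc(C)c(C(=O)OCc2ccccc2)c(O)c1C | intermediate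
13 | benzyl 2-hydroxy-4-(2-hydroxy-4-methoxy-6-methylbenzoyloxy)-3,6-dimethylbenzoate | COc1cc(C)c(C(=O)Oc2cc(C)c(C(=O)OCc3ccccc3)c(O)c2C)c(O)c1 | intermediate
14 | benzyl 4-(3-formyl-2-hydroxy-4-methoxy-6-methylbenzoyloxy)-2-hydroxy-3,6-dimethylbenzoate | COc1cc(C)c(C(=O)Oc2cc(C)c(C(=O)OCc3ccccc3)c(O)c2C)c(O)c1C=O | intermediate
15 | 3-{[4-(benzyloxycarbonyl)-3-hydroxy-2,5-dimethylphenoxy]carbonyl}-2-hydroxy-6-methoxy-4-methylbenzoic acid | COc1cc(C)c(C(=O)Oc2cc(C)c(C(=O)OCc3ccccc3)c(O)c2C)c(O)c1C(=O)O | intermediate
16 | squamatic acid | COc1cc(C)c(C(=O)Oc2cc(C)c(C(=O)O)c(O)c2C)c(O)c1C(=O)O | target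

**Step count and risks**

Total steps: 10. Longest linear sequence: 8 steps (steps 1, 2, 5–10 from 1; equally steps 3–10 from 6).

Steps most likely to fail:

Step 5. The acylketene may be consumed by its own C5 enol oxygen (closure to a 4-hydroxy-2-pyranone) faster than the phenol adds, or the aryl β-keto ester may revert to ketene and phenol at 110 °C. The fallback gives up ketene capture and sets out from 8. The 4-hydroxyl of 8 is esterified with purchased 2-hydroxy-4-methoxy-6-methylbenzoic acid and (CF3CO)2O in toluene at rt. The acid is converted in the flask into 2-hydroxy-4-methoxy-6-methylbenzoic trifluoroacetic anhydride F1, which should acylate only the unchelated 4-hydroxyl. This gives 13 directly, so steps 5–7 are replaced and the route resumes at 13 with step 8.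

Step 6. Ring B may be lost as phenoxide, through Claisen closure of C6 onto C1, lactonisation of the C5 enol oxygen or elimination to the acylketene, before the C2-to-C7 aldol closes. The fallback sets out from 5 and runs the same closure on the dioxinone, where the acyl oxygen is held in the acetal ring and cannot leave.
- Et3N in CH2Cl2, then acid, should give 7-hydroxy-2,2,5-trimethyl-4H-1,3-benzodioxin-4-one F2.
- MeI and K2CO3 in acetone convert it into 7-methoxy-2,2,5-trimethyl-4H-1,3-benzodioxin-4-one F3.
- KOH in aqueous THF, then cold dilute HCl, opens the acetonide to 2-hydroxy-4-methoxy-6-methylbenzoic acid F4, the same acid that the fallback to step 5 buys.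
- F4 is joined to 8 with (CF3CO)2O in toluene through the mixed anhydride 2-hydroxy-4-methoxy-6-methylbenzoic trifluoroacetic anhydride F1.

The fallback comes back to the route at 13.

Step 8. Formation of the magnesium phenoxide at the chelated, ester-deactivated ring A hydroxyl may be sluggish, and the methoxide generated during the long heating may cleave the depside ester. The fallback sets out from 13 and replaces the basic formaldehyde addition by a Lewis-acid electrophilic substitution (Rieche formylation: Cl2CHOMe, TiCl4, CH2Cl2, −20 to 0 °C). The titanium-bound 2-hydroxyl should direct the electrophile to C3, giving benzyl 4-{3-[chloro(methoxy)methyl]-2-hydroxy-4-methoxy-6-methylbenzoyloxy}-2-hydroxy-3,6-dimethylbenzoate F5 (racemic, not isolated). Aqueous acid work-up hydrolyses F5 to the aldehyde, and the route is rejoined at 14.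

Further compounds
F1 | step 5 | 2-hydroxy-4-methoxy-6-methylbenzoic trifluoroacetic anhydride | COc1cc(C)c(C(=O)OC(=O)C(F)(F)F)c(O)c1
F2 | step 6 | 7-hydroxy-2,2,5-trimethyl-4H-1,3-benzodioxin-4-one | Cc1cc(O)cc2OC(C)(C)OC(=O)c12
F3 | step 6 | 7-methoxy-2,2,5-trimethyl-4H-1,3-benzodioxin-4-one | COc1cc(C)c2C(=O)OC(C)(C)Oc2c1
F4 | step 6 | 2-hydroxy-4-methoxy-6-methylbenzoic acid | COc1cc(C)c(C(=O)O)c(O)c1
F5 | step 8 | benzyl 4-{3-[chloro(methoxy)methyl]-2-hydroxy-4-methoxy-6-methylbenzoyloxy}-2-hydroxy-3,6-dimethylbenzoate | COc1cc(C)c(C(=O)Oc2cc(C)c(C(=O)OCc3ccccc3)c(O)c2C)c(O)c1C(Cl)OC
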